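**Retrosynthetic overview**
1. Aplyviolene ⇐ acetylation of the cage hemiacetal ⇐ TFA cascade of a masked dialdehyde–acid. This unveils the acetal aldehyde and the tBu-ester acid and closes the 2,7-dioxabicyclo[3.2.1] lactone-acetal.
2. The quaternary C(Me) next to the ring fusion ⇐ Johnson–Claisen [3,3] of a trans-cyclopentenol. The x–z bond ⇐ Michael addition of the resulting ester enolate to tBu 4,4-dimethoxycrotonate.
3. The cycloheptane ⇐ RCM of a vinyl ketone and a CMe2-allyl group. The gem-dimethyl comes from carvone's isopropenyl group by HAT allylation.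
4. The cyclopentene ⇐ Wolff ring contraction of (R)-carvone, which supplies C5.

Ring order: cyclopentene (Wolff), cycloheptenone (RCM), quaternary centre (Claisen), cage (TFA).

Assumptions: (i) the configurations at the ring fusion CH, x, y, z and the acetal carbon w are set thermodynamically and match the natural product; (ii) "x" is the cage CH bonded to the quaternary carbon, and y, z and w are the other cage carbons.

**Step 1**
Reactants: 1 (R)-(−)-carvone
Product: 2 (5S)-6-(hydroxymethylene)carvone
Conditions: HCO2Et, NaH (cat. EtOH), THF, 0 °C → rt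
Reagents that add atoms: ethyl formate, CCOC=O
Why: Claisen α′-formylation at the only enolisable α-CH2 (C6); the C5 stereocentre is untouched.

**Step 2**
Reactants: 2
Product: 3 (5S)-6-diazocarvone
Conditions: TsN3, Et3N, CH2Cl2, 0 °C → rt
Reagents that add atoms: tosyl azide, Cc1ccc(cc1)S(=O)(=O)N=[N+]=[N-]
Why: deformylative (Regitz) diazo transfer gives the α′-diazo enone.

**Step 3**
Reactants: 3
Product: 4 methyl 2-methyl-5-isopropenylcyclopent-2-ene-1-carboxylate (C5 as in carvone; CH(CO2Me) epimeric mixture)
Conditions: hν (Pyrex, Hg lamp), MeOH, 0 °C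
Reagents that add atoms: methanol, CO
Why: photo-Wolff ring contraction; the vinyl carbon migrates, the ketene is trapped by MeOH, and C5 is retained. The new CH(CO2Me) centre is uncontrolled and is erased at Step 13.

**Step 4**
Reactants: 4
Product: 5 methyl 2-methyl-4-oxo-5-isopropenylcyclopent-2-ene-1-carboxylate
Conditions: CrO3, 3,5-dimethylpyrazole, CH2Cl2, −20 → 0 °C
Reagents that add atoms: chromium trioxide (source of O), O=[Cr](=O)=O
Why: allylic CH2 oxidation of the trisubstituted cyclopentene to the conjugated enone (Salmond–Corey-type oxidation).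

**Step 5**
Reactants: 5
Product: 6 methyl 4-hydroxy-2-methyl-5-isopropenylcyclopent-2-ene-1-carboxylate (OH trans to isopropenyl)
Conditions: Al(OiPr)3, iPrOH, 82 °C
Reagents that add atoms: none
Why: Meerwein–Ponndorf–Verley 1,2-reduction under equilibrating conditions gives the thermodynamically preferred trans alcohol. This fixes the face the Claisen will use. Any OMe→OiPr ester exchange is irrelevant because the ester becomes a Weinreb amide in Step 7.

**Step 6**
Reactants: 6
Product: 7 methyl 4-hydroxy-2-methyl-5-(2-methylpent-4-en-2-yl)cyclopent-2-ene-1-carboxylate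
Conditions: Fe(acac)3, PhSiH3, allyl phenyl sulfone, EtOH, 60 °C
Reagents that add atoms: allyl phenyl sulfone, C=CCS(=O)(=O)c1ccccc1
Why: Fe–H hydrogen-atom transfer to the more reactive 1,1-disubstituted isopropenyl group gives a tertiary radical, which undergoes radical allylation by addition and fragmentation (no new stereocentre).

**Step 7**
Reactants: 7
Product: 8 Weinreb amide of 7
Conditions: MeNHOMe·HCl, iPrMgCl (excess), THF, −20 °C
Reagents that add atoms: N,O-dimethylhydroxylamine, CNOC
Why: the Grignard-mediated Weinreb aminolysis works with the free OH present.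

**Step 8**
Reactants: 8
Product: 9 vinyl ketone
Conditions: CH2=CHMgBr (3 equiv), THF, −78 °C
Reagents that add atoms: vinylmagnesium bromide, C=C[Mg]Br
Why: the Weinreb amide stops at the ketone stage.

**Step 9**
Reactants: 9
Product: 10 cyclohept-2-enone fused to the 3-methylcyclopentene
Conditions: Hoveyda–Grubbs II (10 mol%), toluene (2 mM), 80 °C
Reagents that add atoms: none
Why: RCM of the vinyl ketone with the allyl group closes the seven-membered ring; the gem-dimethyl group favours cyclisation and ethylene is lost.

**Step 10**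
Reactants: 10
Product: 11 saturated cycloheptanone
Conditions: [(Ph3P)CuH]6 (cat.), PhSiH3, toluene, 0 °C
Reagents that add atoms: none
Why: Stryker conjugate reduction is selective for the enone over the trisubstituted alkene and the free OH.

**Step 11**
Reactants: 11
Product: 12 ethyl 2-[(quaternary C)]acetate with C6′=C7 alkene
Conditions: CH3C(OEt)3, EtCO2H (cat.), xylene, 140 °C, sealed tube
Reagents that add atoms: triethyl orthoacetate, CC(OCC)(OCC)OCC
Why: Johnson–Claisen [3,3]-sigmatropic rearrangement is suprafacial, so the new C–C bond forms on the face of the departing C–O bond. With the OH trans to the CMe2 arm, the CH2CO2Et group is delivered anti to the seven-ring and Me ends up syn. This sets the quaternary stereocentre.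

**Step 12**
Reactants: 12
Product: 13 saturated ketoester
Conditions: H2 (1 atm), 10% Pd/C, EtOAc, rt
Reagents that add atoms: none
Why: the disubstituted ring alkene is reduced and the ketone and ester survive (no stereocentre created).

**Step 13**
Reactants: 13
Product: 14 cis-fused ketoester
Conditions: NaOEt, EtOH, rt
Reagents that add atoms: none
Why: epimerisation α to the ketone places the C=O carbon trans to the neighbouring CH2CO2Et, giving the cis-fused 5–7 system as the thermodynamic product.

**Step 14**
Reactants: 14
Product: 15 exocyclic-methylene ester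
Conditions: Ph3P=CH2 (from Ph3PCH3Br, KOtBu), THF, 0 °C → rt
Reagents that add atoms: methylenetriphenylphosphorane, C=P(c1ccccc1)(c1ccccc1)c1ccccc1
Why: Wittig methylenation converts the C=O into the exocyclic alkene and the ring fusion is now fixed.

**Step 15**
Reactants: 16 2,2-dimethoxyacetaldehyde; 17 tert-butyl (triphenylphosphoranylidene)acetate
Product: 18 tert-butyl (E)-4,4-dimethoxybut-2-enoate
Conditions: toluene, 80 °C
Reagents that add atoms: none
Why: Wittig olefination with a stabilised ylide gives the (E)-enoate acceptor.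

**Step 16**
Reactants: 15, 18
Product: 19 Michael adduct (x and z epimeric)
Conditions: LDA, THF, −78 °C; then 18, DMPU, −78 → −40 °C
Reagents that add atoms: none
Why: ester-enolate conjugate addition joins x to z. Both new centres are epimerisable later, so they are not controlled here.

**Step 17**
Reactants: 19
Product: 20 carboxylic acid (ethyl ester cleaved, tBu ester kept)
Conditions: Me3SnOH, 1,2-dichloroethane, 80 °C
Reagents that add atoms: trimethyltin hydroxide, C[Sn](C)(C)O
Why: mild Me3SnOH saponification cleaves the hindered ethyl ester and leaves the tBu ester, acetal and alkene intact.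

**Step 18**
Reactants: 20
Product: 21 primary alcohol
Conditions: ClCO2Et, N-methylmorpholine, THF, −15 °C; then NaBH4, MeOH, 0 °C
Reagents that add atoms: none
Why: the mixed anhydride is reduced by NaBH4, which leaves the tBu ester, acetal and exocyclic alkene alone.

**Step 19**
Reactants: 21
Product: 22 aldehyde
Conditions: Dess–Martin periodinane, NaHCO3, CH2Cl2, rt
Reagents that add atoms: none
Why: mild oxidation to the aldehyde y.

**Step 20**
Reactants: 22
Product: 23 cage hemiacetal
Conditions: TFA, H2O, CH2Cl2 (1:0.1:1), 0 °C → rt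
Reagents that add atoms: water, O
Why: TFA removes the tBu group and hydrolyses the acetal to aldehyde w. The acid then adds to aldehyde y to close the δ-lactone, and the resulting y–OH adds to aldehyde w to close the THF ring. The equilibrating α-centres (x and z) settle into the bridged cage configuration.

**Step 21**
Reactants: 23
Product: 24 aplyviolene
Conditions: Ac2O, pyridine, DMAP (cat.), CH2Cl2, rt
Reagents that add atoms: acetic anhydride, CC(=O)OC(C)=O
Why: O-acetylation of the lactol OH gives the acetoxy acetal; the acetal carbon configuration is assumed to be anomerically controlled.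

**Compound list**
1 | (R)-(−)-carvone | CC1=CC[C@H](CC1=O)C(C)=C | starting material
2 | (5S)-6-(hydroxymethylene)carvone | CC1=CC[C@H](C(=CO)C1=O)C(C)=C | intermediate
3 | (5S)-6-diazocarvone | CC1=CC[C@H](C(=[N+]=[N-])C1=O)C(C)=C | intermediate
4 | methyl 2-methyl-5-isopropenylcyclopent-2-ene-1-carboxylate (C1 epimeric) | C=C(C)[C@@H]1CC=C(C)C1C(=O)OC | intermediate
5 | methyl 2-methyl-4-oxo-5-isopropenylcyclopent-2-ene-1-carboxylate | C=C(C)[C@@H]1C(=O)C=C(C)C1C(=O)OC | intermediate
6 | methyl 4-hydroxy-2-methyl-5-isopropenylcyclopent-2-ene-1-carboxylate (OH trans to isopropenyl) | C=C(C)[C@@H]1[C@@H](O)C=C(C)C1C(=O)OC | intermediate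
7 | 5-(2-methylpent-4-en-2-yl) analogue of 6 | C=CCC(C)(C)[C@@H]1[C@@H](O)C=C(C)C1C(=O)OC | intermediate
8 | Weinreb amide of 7 | C=CCC(C)(C)[C@@H]1[C@@H](O)C=C(C)C1C(=O)N(C)OC | intermediate
9 | vinyl ketone | C=CCC(C)(C)[C@@H]1[C@@H](O)C=C(C)C1C(=O)C=C | intermediate
10 | 5–7 fused cycloheptenone, allylic OH trans to the gem-dimethyl arm | O=C1C=CCC(C)(C)[C@@H]2[C@@H](O)C=C(C)C12 | intermediate
11 | saturated cycloheptanone | O=C1CCCC(C)(C)[C@@H]2[C@@H](O)C=C(C)C12 | intermediate
12 | Claisen ester, C6′=C7 alkene | O=C1CCCC(C)(C)[C@@H]2C=C[C@@](C)(CC(=O)OCC)C12 | intermediate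
13 | saturated ketoester | O=C1CCCC(C)(C)[C@@H]2CC[C@@](C)(CC(=O)OCC)C12 | intermediate
14 | cis-fused ketoester | O=C1CCCC(C)(C)[C@@H]2CC[C@@](C)(CC(=O)OCC)[C@H]12 | intermediate
15 | exocyclic-methylene ester | C=C1CCCC(C)(C)[C@@H]2CC[C@@](C)(CC(=O)OCC)[C@H]12 | intermediate
16 | 2,2-dimethoxyacetaldehyde | COC(OC)C=O | starting material
17 | tert-butyl (triphenylphosphoranylidene)acetate | CC(C)(C)OC(=O)C=P(c1ccccc1)(c1ccccc1)c1ccccc1 | starting material
18 | tert-butyl (E)-4,4-dimethoxybut-2-enoate | CC(C)(C)OC(=O)/C=C/C(OC)OC | intermediate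
19 | Michael adduct | C=C1CCCC(C)(C)[C@@H]2CC[C@@](C)(C(C(=O)OCC)C(C(OC)OC)CC(=O)OC(C)(C)C)[C@H]12 | intermediate
20 | acid | C=C1CCCC(C)(C)[C@@H]2CC[C@@](C)(C(C(=O)O)C(C(OC)OC)CC(=O)OC(C)(C)C)[C@H]12 | intermediate
21 | primary alcohol | C=C1CCCC(C)(C)[C@@H]2CC[C@@](C)(C(CO)C(C(OC)OC)CC(=O)OC(C)(C)C)[C@H]12 | intermediate
22 | aldehyde | C=C1CCCC(C)(C)[C@@H]2CC[C@@](C)(C(C=O)C(C(OC)OC)CC(=O)OC(C)(C)C)[C@H]12 | intermediate
23 | cage hemiacetal | C=C1CCCC(C)(C)[C@@H]2CC[C@@](C)([C@@H]3[C@@H]4OC(=O)C[C@H]3[C@H](O)O4)[C@H]12 | intermediate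
24 | aplyviolene | C=C1CCCC(C)(C)[C@@H]2CC[C@@](C)([C@@H]3[C@@H]4OC(=O)C[C@H]3[C@H](OC(C)=O)O4)[C@H]12 | target

**Total step count:** 21 (including the one-step acceptor branch).
**Longest linear sequence:** 20 steps, from 1 to 24.

**Three steps most likely to fail**
1. **Step 16 (Michael addition).** The neopentyl-type ester enolate is very hindered and the acceptor is β-branched. Fallback: drop Steps 11–18 and instead ester-couple alcohol 11 with HO2C–CH2–C(=CHOMe)–CH2CO2tBu, then run an Ireland–Claisen that installs x, y, z and w in the [3,3] step itself.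
2. **Step 4 (allylic oxidation).** Oxidation at C6′ competes with the isopropenyl and ring C–H positions. Fallback: skip the allylic alcohol and Claisen entirely. Do an Fe(acac)3/PhSiH3 HAT–Giese coupling of the Cq=C7 alkene in ketone 11 with a Stobbe-derived acceptor, (MeO)2CH–CH=C(CO2Me)CH2CO2tBu.
3. **Step 6 (HAT allylation).** The trisubstituted ring alkene may compete with the isopropenyl group. Fallback: generate the tertiary cation from the isopropenyl group with a Lewis acid (TiCl4) and trap it with allyltrimethylsilane (ionic allylation) to give the same CMe2-allyl compound 7.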